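The tetrahydrofuran ring F (O1–C2–C9–C10–C8a) is disconnected at O1–C2 and C9–C10, a formal (3+2) retron. The precursor is a benzobicyclo[3.3.1]nonenone (rings A, D, E) whose C8a carries a free hydroxyl, whose C10 is a benzylic CH2 para to a catechol hydroxyl of ring D, and whose C4a carries a (1E,3E)-dienyl chain with C2 cis to C4a. Catechol oxidation gives an o-quinone that tautomerises to a quinone methide at C10; 7-endo attack of C9 and capture of the dienyl cation at C2 by O1 close rings F and P and set C2, C9 and C10 in one operation. C8a comes from a catalytic asymmetric phenol dearomatisation.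

Key step: step 16

Atom labels (chromene-type numbering of the core, used for the target and for the corresponding atoms of its precursors):
- Ring P (2H-pyran): O1, C2, C3 (bears the 3-hydroxy-2,4-dimethoxyphenyl group), C4, C4a, C8a.
- Ring A (cyclohexenone): C4a, C5, C6 (C=O), C7 (C–OH), C8 (CH2), C8a.
- Ring F (tetrahydrofuran): O1, C2, C9 (bears the 4-hydroxy-2-methoxybenzyl group), C10, C8a.
- Ring D: the catechol ring, bonded to C10 and C7.
- Ring E: the carbocycle C8a–C8–C7–(two carbons of ring D)–C10.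
- In these labels the target is (2S,7S,8aR,9S,10R).
- TBS = tert-butyldimethylsilyl, TIPS = triisopropylsilyl.

Assumption 1: 2-bromo-4,5-dihydroxybenzaldehyde is treated as a catalogue compound.
Assumption 2: the sense of induction of the chiral iodoarene in step 6 cannot be predicted with certainty; the catalyst enantiomer that delivers the (S)-quinol is used.

Step 1
Reactants: 1 2-bromo-4,5-dihydroxybenzaldehyde
Product: 2 4-(allyloxy)-2-bromo-5-hydroxybenzaldehyde
Conditions: allyl bromide (1.05 equiv), NaHCO3 (1.5 equiv), NaI (cat.), DMF, 40 °C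
Reagents that add atoms: allyl bromide, C=CCBr
Why: Williamson etherification in which NaHCO3 deprotonates only the more acidic 4-OH (para to the formyl group), so mono-allylation should be regioselective; no stereocenter is formed.

Step 2
Reactants: 2 4-(allyloxy)-2-bromo-5-hydroxybenzaldehyde
Product: 3 4-(allyloxy)-2-bromo-5-(TBSO)benzaldehyde
Conditions: TBSCl, imidazole, DMF, rt
Reagents that add atoms: tert-butyldimethylsilyl chloride, CC(C)(C)[Si](C)(C)Cl
Why: Imidazole-promoted silylation of the remaining phenol, which later becomes the fluoride-labile enol ether oxygen on C7; no stereocenter is formed.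

Step 3
Reactants: 4 4-bromobenzene-1,2-diol
Product: 5 4-bromo-1,2-bis(TBSO)benzene
Conditions: TBSCl (2.3 equiv), imidazole, DMF, rt
Reagents that add atoms: tert-butyldimethylsilyl chloride, CC(C)(C)[Si](C)(C)Cl
Why: Imidazole-promoted double silylation of the catechol that becomes ring D; no stereocenter is formed.

Step 4
Reactants: 5 4-bromo-1,2-bis(TBSO)benzene; 3 4-(allyloxy)-2-bromo-5-(TBSO)benzaldehyde
Product: 8 1-(allyloxy)-5-bromo-4-[3,4-bis(TBSO)benzyl]-2-(TBSO)benzene, via aryllithium 6 (not isolated), via lithium carbinolate 7 (not isolated)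
Conditions: n-BuLi, THF, −78 °C; add 3, −78 °C; then Et3SiH (3 equiv), CF3CO2H (5 equiv), CH2Cl2 co-solvent, −78 → 0 °C
Reagents that add atoms: none
Why: Bromine–lithium exchange on 5, 1,2-addition of the aryllithium to the aldehyde (faster than exchange with the aryl bromide of 3 at −78 °C) and ionic hydrogenation of the doubly benzylic carbinol through a benzhydryl cation stabilised by two para-oxygen substituents should give the diarylmethane (C10 as CH2) with no stereocenter left.

Step 5
Reactants: 8 1-(allyloxy)-5-bromo-4-[3,4-bis(TBSO)benzyl]-2-(TBSO)benzene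
Product: 9 5-bromo-4-[3,4-bis(TBSO)benzyl]-2-(TBSO)phenol
Conditions: Pd(PPh3)4 (3 mol %), morpholine (3 equiv), THF, rt
Reagents that add atoms: none
Why: Tsuji–Trost deallylation in which zerovalent palladium ionises the aryl allyl ether and morpholine traps the π-allyl complex, while the aryl bromide and the silyl ethers should stay untouched at room temperature.

Step 6
Reactants: 9 5-bromo-4-[3,4-bis(TBSO)benzyl]-2-(TBSO)phenol
Product: 10 (S)-5-bromo-4-[3,4-bis(TBSO)benzyl]-4-hydroxy-2-(TBSO)cyclohexa-2,5-dien-1-one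
Conditions: C2-symmetric 2,2'-[(2-iodo-1,3-phenylene)bis(oxy)]bis[N-(2,4,6-trimethylphenyl)propanamide] (10 mol %, of the enantiomeric series that gives 10), 3-chloroperbenzoic acid (1.3 equiv), MeCN/H2O (10:1), −20 °C
Reagents that add atoms: water, O
Why: Catalytic asymmetric hydroxylative phenol dearomatisation in which the chiral aryl-λ3-iodane formed from the iodoarene and the peracid binds the phenol oxygen and water adds to the para carbon C8a (alkyl-substituted, while the ortho carbon is shielded by the bulky silyloxy group), the lactamide arms of the catalyst selecting the face so that C8a should form as (S).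

Step 7
Reactants: 11 2,6-dimethoxyphenol
Product: 12 tert-butyl(2,6-dimethoxyphenoxy)dimethylsilane
Conditions: TBSCl, imidazole, DMF, 40 °C
Reagents that add atoms: tert-butyldimethylsilyl chloride, CC(C)(C)[Si](C)(C)Cl
Why: Imidazole-promoted silylation of the phenol, which removes its para-directing effect before the halogenation; no stereocenter is formed.

Step 8
Reactants: 12 tert-butyl(2,6-dimethoxyphenoxy)dimethylsilane
Product: 13 tert-butyl(3-iodo-2,6-dimethoxyphenoxy)dimethylsilane
Conditions: N-iodosuccinimide, CF3CO2H (cat.), MeCN, 0 °C → rt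
Reagents that add atoms: N-iodosuccinimide, O=C1CCC(=O)N1I
Why: Electrophilic aromatic iodination at the position ortho to one methoxy group and para to the other, the doubly flanked silyloxy group being twisted out of conjugation (the regiochemistry of 4-halogenation of 1,2,3-trialkoxybenzenes).

Step 9
Reactants: 13 tert-butyl(3-iodo-2,6-dimethoxyphenoxy)dimethylsilane
Product: 15 tert-butyl(3-ethynyl-2,6-dimethoxyphenoxy)dimethylsilane, via silylalkyne 14 (not isolated)
Conditions: ethynyltrimethylsilane, PdCl2(PPh3)2 (3 mol %), CuI (5 mol %), Et3N, THF, 45 °C; then MeOH, K2CO3 (cat.), rt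
Reagents that add atoms: ethynyltrimethylsilane, C#C[Si](C)(C)C
Why: Sonogashira coupling followed by methanolysis of the alkynyl C–Si bond, which the aryl silyl ether, shielded by two ortho methoxy groups, should survive.

Step 10
Reactants: 16 4-bromo-3-methoxyphenol
Product: 17 (4-bromo-3-methoxyphenoxy)triisopropylsilane
Conditions: TIPSCl, imidazole, DMF, rt
Reagents that add atoms: triisopropylsilyl chloride, CC(C)[Si](Cl)(C(C)C)C(C)C
Why: Imidazole-promoted silylation giving an aryl silyl ether robust enough for the Grignard and methanolysis steps; no stereocenter is formed.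

Step 11
Reactants: 17 (4-bromo-3-methoxyphenoxy)triisopropylsilane
Product: 20 triisopropyl[3-methoxy-4-(prop-2-yn-1-yl)phenoxy]silane, via arylmagnesium bromide 18 (not isolated), via silylalkyne 19 (not isolated)
Conditions: Mg, THF, 50 °C; CuBr·SMe2 (5 mol %), 3-bromo-1-(trimethylsilyl)prop-1-yne, −20 °C → rt; then MeOH, K2CO3 (cat.), rt
Reagents that add atoms: 3-bromo-1-(trimethylsilyl)prop-1-yne, C[Si](C)(C)C#CCBr
Why: Grignard formation, copper-catalysed SN2 coupling with the propargylic bromide (the silyl cap disfavours the SN2′ route to an allene) and protodesilylation of the alkynylsilane by methoxide should give the 3-arylpropyne.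

Step 12
Reactants: 20 triisopropyl[3-methoxy-4-(prop-2-yn-1-yl)phenoxy]silane
Product: 22 (E)-[4-(3-iodoprop-2-en-1-yl)-3-methoxyphenoxy]triisopropylsilane, via alkenylzirconocene 21 (not isolated)
Conditions: Cp2Zr(H)Cl (1.2 equiv), THF, rt; then I2, 0 °C
Reagents that add atoms: iodine, II
Why: Hydrozirconation adds Zr–H syn with zirconium on the terminal carbon, and iodinolysis of the C–Zr bond with retention should give the (E)-alkenyl iodide.

Step 13
Reactants: 15 tert-butyl(3-ethynyl-2,6-dimethoxyphenoxy)dimethylsilane; 22 (E)-[4-(3-iodoprop-2-en-1-yl)-3-methoxyphenoxy]triisopropylsilane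
Product: 23 2-{(1E,3E)-2-[3-(TBSO)-2,4-dimethoxyphenyl]-5-[2-methoxy-4-(TIPSO)phenyl]penta-1,3-dien-1-yl}-4,4,5,5-tetramethyl-1,3,2-dioxaborolane
Conditions: bis(pinacolato)diboron (1.2 equiv), CuCl (10 mol %), PCy3 (12 mol %), PdCl2(dppf) (5 mol %; dppf = 1,1'-bis(diphenylphosphino)ferrocene), NaOtBu (1.5 equiv), toluene, rt
Reagents that add atoms: bis(pinacolato)diboron, CC1(C)OB(OC1(C)C)B1OC(C)(C)C(C)(C)O1
Why: Copper/palladium-cocatalysed alkenylboration of a terminal alkyne, in which syn-borylcupration puts boron on the terminal carbon and copper on the aryl-bearing carbon and cross-coupling with the alkenylpalladium iodide from 22 proceeds with retention, so boron should end cis to the new dienyl carbon (1E) with the 3E geometry kept.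

Step 14
Reactants: 10 (S)-5-bromo-4-[3,4-bis(TBSO)benzyl]-4-hydroxy-2-(TBSO)cyclohexa-2,5-dien-1-one; 23 the dienyl pinacol boronate
Product: 24 (S)-4-[3,4-bis(TBSO)benzyl]-4-hydroxy-2-(TBSO)-5-{(1E,3E)-2-[3-(TBSO)-2,4-dimethoxyphenyl]-5-[2-methoxy-4-(TIPSO)phenyl]penta-1,3-dien-1-yl}cyclohexa-2,5-dien-1-one
Conditions: PdCl2(dppf) (5 mol %), K3PO4 (2 M aq., 3 equiv), THF, 35 °C, degassed
Reagents that add atoms: none
Why: Suzuki–Miyaura coupling of the β-bromoenone with retention at both sp2 carbons, so C4a should end cis to C2 across C4=C3, the mild temperature avoiding 6π-electrocyclisation of the cis-triene and leaving the C8a stereocenter untouched.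

Step 15
Reactants: 24 the fully silylated dienyl quinol
Product: 26 cage catechol (7S,8aS), via desilylated quinol 25 (not isolated)
Conditions: HF (48 % aq., excess), MeCN, 0 °C → rt
Reagents that add atoms: none
Why: Removal of the five silyl groups frees the diosphenol, whose 1,2-dione tautomer should undergo intramolecular Friedel–Crafts hydroxyalkylation at C7 by the ring-D carbon para to a hydroxyl (6-exo-trig; the ortho carbon between CH2 and OH is more hindered), the one-carbon C8 bridge allowing attack only from the C10 side so that C7 is relayed from C8a as (S) and the bridgehead carbinol cannot ionise further.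

Step 16
Reactants: 26 cage catechol (7S,8aS)
Product: 29 CNP0246028.1 (the target; 2S,7S,8aR,9S,10R in the core labels), via ortho-quinone 27 (not isolated), via quinone methide 28 (not isolated)
Conditions: Ag2O (1.05 equiv), MeCN, 0 °C, dark; filter; then (CF3)2CHOH, CF3CO2H (10 mol %), 0 °C → rt, high dilution
Reagents that add atoms: none
Why: Ag2O oxidises the catechol (much more easily oxidised than the two monophenols) to ortho-quinone 27, which tautomerises by loss of a C10 proton to the 2-hydroxy-para-quinone methide 28, and O-protonation makes C10 a benzylic cation next to the C8a hydroxyl, i.e. the 1,3-dipole equivalent O1–C8a–C10. The (E)-alkene C9=C2 attacks C10 (7-endo-trig, closing the carbocycle C10–C8a–C4a–C4–C3–C2–C9) and the resulting dienyl cation is captured at C2 by O1, a single transannular C–O bond formation that closes both the five-membered ring F and the six-membered ring P. The closest known reaction types are the acid-promoted formal (3+2) annulation of para-quinone methides or β-hydroxy benzylic cations with alkenes, cation–olefin cyclisation with hydroxyl termination, and the ortho-quinone to quinone methide tautomerisation of 4-alkylcatechols. At C10 the tether through C4a (axial on ring E) can reach only one face of the planar carbon, which places ring D endo; at C9 suprafacial addition to the (E)-alkene places the benzyl group exo and trans to ring D; C2 is a bridgehead fixed by the bicycle, so all three centers are relayed from C8a and C7. The step needs chemoselective catechol oxidation and attack by the alkene rather than by an arene, which the substrate secures because the dimethoxyphenyl ring is trans to C4a on C4=C3 and the benzyl arene could only close a ten-membered ring.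

Compound list
1 | 2-bromo-4,5-dihydroxybenzaldehyde | O=Cc1cc(O)c(O)cc1Br | starting material
2 | 4-(allyloxy)-2-bromo-5-hydroxybenzaldehyde | O=Cc1cc(O)c(OCC=C)cc1Br | intermediate
3 | 4-(allyloxy)-2-bromo-5-(TBSO)benzaldehyde | O=Cc1cc(O[Si](C)(C)C(C)(C)C)c(OCC=C)cc1Br | intermediate
4 | 4-bromobenzene-1,2-diol | Oc1ccc(Br)cc1O | starting material
5 | 4-bromo-1,2-bis(TBSO)benzene | CC(C)(C)[Si](C)(C)Oc1ccc(Br)cc1O[Si](C)(C)C(C)(C)C | intermediate
6 | [3,4-bis(TBSO)phenyl]lithium | [Li]c1ccc(O[Si](C)(C)C(C)(C)C)c(O[Si](C)(C)C(C)(C)C)c1 | intermediate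
7 | lithium [4-(allyloxy)-2-bromo-5-(TBSO)phenyl][3,4-bis(TBSO)phenyl]methanolate (racemic) | [Li]OC(c1ccc(O[Si](C)(C)C(C)(C)C)c(O[Si](C)(C)C(C)(C)C)c1)c1cc(O[Si](C)(C)C(C)(C)C)c(OCC=C)cc1Br | intermediate
8 | 1-(allyloxy)-5-bromo-4-[3,4-bis(TBSO)benzyl]-2-(TBSO)benzene | C=CCOc1cc(Br)c(Cc2ccc(O[Si](C)(C)C(C)(C)C)c(O[Si](C)(C)C(C)(C)C)c2)cc1O[Si](C)(C)C(C)(C)C | intermediate
9 | 5-bromo-4-[3,4-bis(TBSO)benzyl]-2-(TBSO)phenol | Oc1cc(Br)c(Cc2ccc(O[Si](C)(C)C(C)(C)C)c(O[Si](C)(C)C(C)(C)C)c2)cc1O[Si](C)(C)C(C)(C)C | intermediate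
10 | (S)-5-bromo-4-[3,4-bis(TBSO)benzyl]-4-hydroxy-2-(TBSO)cyclohexa-2,5-dien-1-one | O[C@@]1(Cc2ccc(O[Si](C)(C)C(C)(C)C)c(O[Si](C)(C)C(C)(C)C)c2)C=C(O[Si](C)(C)C(C)(C)C)C(=O)C=C1Br | intermediate
11 | 2,6-dimethoxyphenol | COc1cccc(OC)c1O | starting material
12 | tert-butyl(2,6-dimethoxyphenoxy)dimethylsilane | COc1cccc(OC)c1O[Si](C)(C)C(C)(C)C | intermediate
13 | tert-butyl(3-iodo-2,6-dimethoxyphenoxy)dimethylsilane | COc1ccc(I)c(OC)c1O[Si](C)(C)C(C)(C)C | intermediate
14 | tert-butyl{2,6-dimethoxy-3-[(trimethylsilyl)ethynyl]phenoxy}dimethylsilane | COc1ccc(C#C[Si](C)(C)C)c(OC)c1O[Si](C)(C)C(C)(C)C | intermediate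
15 | tert-butyl(3-ethynyl-2,6-dimethoxyphenoxy)dimethylsilane | COc1ccc(C#C)c(OC)c1O[Si](C)(C)C(C)(C)C | intermediate
16 | 4-bromo-3-methoxyphenol | COc1cc(O)ccc1Br | starting material
17 | (4-bromo-3-methoxyphenoxy)triisopropylsilane | COc1cc(O[Si](C(C)C)(C(C)C)C(C)C)ccc1Br | intermediate
18 | [2-methoxy-4-(TIPSO)phenyl]magnesium bromide | COc1cc(O[Si](C(C)C)(C(C)C)C(C)C)ccc1[Mg]Br | intermediate
19 | triisopropyl{3-methoxy-4-[3-(trimethylsilyl)prop-2-yn-1-yl]phenoxy}silane | COc1cc(O[Si](C(C)C)(C(C)C)C(C)C)ccc1CC#C[Si](C)(C)C | intermediate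
20 | triisopropyl[3-methoxy-4-(prop-2-yn-1-yl)phenoxy]silane | COc1cc(O[Si](C(C)C)(C(C)C)C(C)C)ccc1CC#C | intermediate
21 | chloro{(E)-3-[2-methoxy-4-(TIPSO)phenyl]prop-1-en-1-yl}zirconocene | COc1cc(O[Si](C(C)C)(C(C)C)C(C)C)ccc1C/C=C/[Zr](Cl)(C1C=CC=C1)C1C=CC=C1 | intermediate
22 | (E)-[4-(3-iodoprop-2-en-1-yl)-3-methoxyphenoxy]triisopropylsilane | COc1cc(O[Si](C(C)C)(C(C)C)C(C)C)ccc1C/C=C/I | intermediate
23 | 2-{(1E,3E)-2-[3-(TBSO)-2,4-dimethoxyphenyl]-5-[2-methoxy-4-(TIPSO)phenyl]penta-1,3-dien-1-yl}-4,4,5,5-tetramethyl-1,3,2-dioxaborolane (boron cis to the dienyl carbon) | CC1(C)OB(OC1(C)C)/C=C(/c1ccc(OC)c(O[Si](C)(C)C(C)(C)C)c1OC)\C=C\Cc1ccc(O[Si](C(C)C)(C(C)C)C(C)C)cc1OC | intermediate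
24 | (S)-4-[3,4-bis(TBSO)benzyl]-4-hydroxy-2-(TBSO)-5-{(1E,3E)-2-[3-(TBSO)-2,4-dimethoxyphenyl]-5-[2-methoxy-4-(TIPSO)phenyl]penta-1,3-dien-1-yl}cyclohexa-2,5-dien-1-one | O[C@@]1(Cc2ccc(O[Si](C)(C)C(C)(C)C)c(O[Si](C)(C)C(C)(C)C)c2)C=C(O[Si](C)(C)C(C)(C)C)C(=O)C=C1/C=C(/c1ccc(OC)c(O[Si](C)(C)C(C)(C)C)c1OC)\C=C\Cc1ccc(O[Si](C(C)C)(C(C)C)C(C)C)cc1OC | intermediate
25 | (S)-4-(3,4-dihydroxybenzyl)-2,4-dihydroxy-5-[(1E,3E)-2-(3-hydroxy-2,4-dimethoxyphenyl)-5-(4-hydroxy-2-methoxyphenyl)penta-1,3-dien-1-yl]cyclohexa-2,5-dien-1-one | O[C@@]1(Cc2ccc(O)c(O)c2)C=C(O)C(=O)C=C1/C=C(/c1ccc(OC)c(O)c1OC)\C=C\Cc1ccc(O)cc1OC | intermediate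
26 | cage catechol, (5S,9S)-2,3,5,9-tetrahydroxy-8-[(1E,3E)-2-(3-hydroxy-2,4-dimethoxyphenyl)-5-(4-hydroxy-2-methoxyphenyl)penta-1,3-dien-1-yl]-9,10-dihydro-5,9-methanobenzo[8]annulen-6(5H)-one (7S,8aS in the core labels; C10 is CH2) | O[C@@]12C[C@@](O)(C(=O)C=C1/C=C(/c1ccc(OC)c(O)c1OC)\C=C\Cc1ccc(O)cc1OC)c1cc(O)c(O)cc1C2 | intermediate
27 | ortho-quinone of 26 (ring D oxidised to the 1,2-dione; 7S,8aS) | O[C@@]12C[C@@](O)(C(=O)C=C1/C=C(/c1ccc(OC)c(O)c1OC)\C=C\Cc1ccc(O)cc1OC)C1=CC(=O)C(=O)C=C1C2 | intermediate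
28 | 2-hydroxy-para-quinone methide tautomer of 27 (C10=C double bond into ring D; 7S,8aR) | O[C@@]12C[C@@](O)(C(=O)C=C1/C=C(/c1ccc(OC)c(O)c1OC)\C=C\Cc1ccc(O)cc1OC)C1=CC(=O)C(O)=CC1=C2 | intermediate
29 | CNP0246028.1, (2S,7S,8aR,9S,10R) in the core labels: ring-D aryl endo on C10, benzyl group exo on C9 and trans to it | COc1cc(O)ccc1C[C@@H]1[C@@H]2O[C@@]34C[C@@](O)(C(=O)C=C3C=C2c2ccc(OC)c(O)c2OC)c2cc(O)c(O)cc2[C@@H]14 | target

Total step count: 16. Longest linear sequence: 8 steps (steps 1, 2, 4, 5, 6, 14, 15, 16).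

Steps most likely to fail

1. Step 16 (key step). The terminal alkene of the trienone is only weakly nucleophilic, so the quinone methide may oligomerise, add water or be reduced back before the 7-endo attack, and the product catechol may be over-oxidised by remaining oxidant. Fallback: set out from 26 and run the Ag2O oxidation in methanol/CH2Cl2, so that the quinone methide is trapped by solvent as the C10 methyl ether of 26, F1 (both C10 epimers, isolable, no oxidant left). F1 is then ionised with Sc(OTf)3 (10 mol %) in CH2Cl2/(CF3)2CHOH at −20 °C, which regenerates the C10 cation under non-oxidising conditions at high dilution and should close to 29.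

2. Step 6. The chiral iodane may discriminate the faces of the phenol poorly, and water may add ortho instead of para. Fallback: set out from 9 and hydroxylate with PhI(OAc)2 in MeCN/H2O at 0 °C to the racemic quinol F2. The enantiomers are separated by preparative chromatography on an amylose tris(3,5-dimethylphenylcarbamate) stationary phase, and the (S)-enantiomer re-enters the route as 10.

3. Step 15. During the acidic desilylation the liberated quinol may undergo conjugate arylation at C8 instead of carbonyl addition at C7, or the quinol and the cis-triene may rearrange before the cage closes. Fallback: set out from 10 and close the cage before the triene exists. HF (48 % aq.) in MeCN on 10 should give the cage bromoenone F3. Suzuki–Miyaura coupling of F3 with 23 (PdCl2(dppf), K3PO4, THF/H2O, 35 °C) should give the cage dienyl catechol F4, which still carries the two side-chain silyl ethers. HF·pyridine in THF removes them, and the sequence comes back to the route at 26.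

Further compounds
F1 | step 16 | C10 methyl ether of cage catechol 26 (7S,8aS; mixture of C10 epimers) | O[C@@]12C[C@@](O)(C(=O)C=C1/C=C(/c1ccc(OC)c(O)c1OC)\C=C\Cc1ccc(O)cc1OC)c1cc(O)c(O)cc1C2OC
F2 | step 6 | racemic 5-bromo-4-[3,4-bis(TBSO)benzyl]-4-hydroxy-2-(TBSO)cyclohexa-2,5-dien-1-one | OC1(Cc2ccc(O[Si](C)(C)C(C)(C)C)c(O[Si](C)(C)C(C)(C)C)c2)C=C(O[Si](C)(C)C(C)(C)C)C(=O)C=C1Br
F3 | step 15 | cage bromoenone, (5S,9S)-8-bromo-2,3,5,9-tetrahydroxy-9,10-dihydro-5,9-methanobenzo[8]annulen-6(5H)-one | O[C@@]12C[C@@](O)(C(=O)C=C1Br)c1cc(O)c(O)cc1C2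
F4 | step 15 | cage dienyl catechol with TBS and TIPS ethers on the two side-chain phenols (7S,8aS in the core labels) | O[C@@]12C[C@@](O)(C(=O)C=C1/C=C(/c1ccc(OC)c(O[Si](C)(C)C(C)(C)C)c1OC)\C=C\Cc1ccc(O[Si](C(C)C)(C(C)C)C(C)C)cc1OC)c1cc(O)c(O)cc1C2
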